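**Retrosynthetic overview**

1. Target 35 ⇐ 34 (two allyl ethers off) ⇐ 33 (LiBH4) ⇐ Evans syn-aldol of the core-bound glycolyl imide 24 with aldehyde 32; this joins the pre-built erythro end unit G1 to the core and sets the threo middle unit G2 (7R,8R).
2. The two erythro units (G3 in 22, G1 in 32) ⇐ Evans syn-aldol (threo) followed by Mitsunobu inversion at the benzylic C7; the two syringyl phenols of the core are told apart as allyl and TIPS ethers.
3. Core 14 ⇐ epoxy cinnamyl ether 9 by the key cascade: Cp2TiCl opens the epoxide to a C8 radical, 5-exo cyclisation makes the C8–C8' bond and tetrahydrofuran ring A (C7–O–C9'–C8'–C8), then iodine makes benzylic C7' electrophilic and the C9 oxygen closes ring B (C8–C9–O–C7'–C8'). C7 alone relays C8, C8' and C7'.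
4. 9 ⇐ epoxy alcohol 4 (syringaldehyde; C7 set by Sharpless kinetic resolution) + cinnamyl bromide 8 (methyl sinapate): two syringyl C6–C3 units tied through oxygen, a tethered counterpart of the β–β dimerisation of sinapyl alcohol.
5. Enabling feature: in the cis-fused 3,7-dioxabicyclo[3.3.0]octane each bridgehead (C8, C8') lies between an O–CH2 carbon and an O–CH(aryl) carbon. C8 can therefore come from a C8–C9 epoxide as a β-oxygenated radical, C8'=C7' can be a styrene-type acceptor held to C7 through O–C9', and the para-oxygenated 3,5-dimethoxyphenyl ring on C7' lets that carbon go from radical to quinone-methide-type cation for the second C–O closure.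

Key step: step 8

Remark on locants: lignan numbering (C7 benzylic, C8, C9 = CH2O of each C6–C3 unit); S is the syringyl unit that will carry the two-unit arm, S' the other (primed locants); G1 (terminal), G2 (middle) and G3 (on S') are the guaiacylglycerol units; Xc is the 4-benzyl-2-oxooxazolidin-3-yl auxiliary.

Assumption: the enantiomeric 4-benzyl-3-(chloroacetyl)oxazolidin-2-ones 16 and 26 are taken as catalogue compounds; each is otherwise one N-acylation from the commercial oxazolidinone.

**Route**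

Step 1
Reactants: 1 syringaldehyde
Product: 2 TIPS-protected syringaldehyde (3,5-dimethoxy-4-(triisopropylsilyloxy)benzaldehyde)
Conditions: TIPSCl, imidazole, DMF, rt
Reagents that add atoms: triisopropylsilyl chloride CC(C)[Si](Cl)(C(C)C)C(C)C
Why: Imidazole-promoted O-silylation of the acidic phenol; the hindered aryl TIPS ether should survive Grignard, hydride, carbonate and Cp2TiCl and later leave with fluoride while allyl ethers and esters stay.

Step 2
Reactants: 2 TIPS-protected syringaldehyde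
Product: 3 racemic 1-[3,5-dimethoxy-4-(triisopropylsilyloxy)phenyl]prop-2-en-1-ol
Conditions: CH2=CHMgBr, THF, −78 → 0 °C; aq. NH4Cl
Reagents that add atoms: vinylmagnesium bromide C=C[Mg]Br
Why: Grignard 1,2-addition to the aldehyde gives the racemic aryl vinyl carbinol; the aryl silyl ether is inert at low temperature.

Step 3
Reactants: 3 racemic aryl vinyl carbinol
Product: 4 erythro epoxy alcohol (S)-[3,5-dimethoxy-4-(triisopropylsilyloxy)phenyl][(2R)-oxiran-2-yl]methanol
Conditions: Ti(OiPr)4 (cat.), L-(+)-diisopropyl tartrate, tBuOOH (0.45 equiv), 4 Å MS, CH2Cl2, −20 °C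
Reagents that add atoms: tert-butyl hydroperoxide CC(C)(C)OO
Why: Sharpless kinetic resolution: with the L-(+)-tartrate catalyst the (R)-carbinol should be the fast-reacting enantiomer and be epoxidised to the erythro epoxy alcohol, so C7 (the one stereocentre the core inherits) is set by catalysis and the epoxide is installed in the same operation; the run is stopped below half conversion.

Step 4
Reactants: 5 methyl sinapate
Product: 6 methyl (E)-3-[4-(allyloxy)-3,5-dimethoxyphenyl]acrylate
Conditions: allyl bromide, K2CO3, DMF, 50 °C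
Reagents that add atoms: allyl bromide C=CCBr
Why: Williamson O-allylation of the phenoxide; allyl is chosen because zerovalent palladium removes it while TIPS, esters and benzylic ethers stay.

Step 5
Reactants: 6 O-allyl methyl sinapate
Product: 7 (E)-3-[4-(allyloxy)-3,5-dimethoxyphenyl]prop-2-en-1-ol
Conditions: DIBAL-H (iBu2AlH), CH2Cl2, −78 °C; aq. KNaC4H4O6
Reagents that add atoms: none
Why: DIBAL-H 1,2-reduction of the cinnamate ester to the allylic alcohol leaves both alkenes and the E geometry untouched.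

Step 6
Reactants: 7 O-allyl sinapyl alcohol
Product: 8 (E)-cinnamyl bromide 2-(allyloxy)-5-(3-bromoprop-1-enyl)-1,3-dimethoxybenzene
Conditions: CBr4, PPh3, CH2Cl2, 0 °C; used at once
Reagents that add atoms: carbon tetrabromide BrC(Br)(Br)Br
Why: Appel bromination under neutral conditions gives the reactive, electron-rich allylic bromide without acid that could harm the aryl allyl ether.

Step 7
Reactants: 4 erythro epoxy alcohol; 8 cinnamyl bromide
Product: 9 epoxy cinnamyl ether (2R)-2-[(S)-{[(E)-3-(4-allyloxy-3,5-dimethoxyphenyl)prop-2-enyl]oxy}[3,5-dimethoxy-4-(triisopropylsilyloxy)phenyl]methyl]oxirane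
Conditions: NaH, Bu4NI (cat.), THF/DMF, 0 °C
Reagents that add atoms: none
Why: Williamson etherification of the secondary alkoxide with the allylic bromide in aprotic medium at 0 °C should outrun Payne rearrangement; the C7–O bond is not broken, so C7 keeps its configuration.

Step 8
Reactants: 9 epoxy cinnamyl ether
Product: 14 (7R,8S,7'R,8'S)-syringaresinol 4-O-TIPS 4'-O-allyl diether, via β-titanoxy C8 radical 10 (not isolated), via cyclised benzylic radical 11 (not isolated), via benzylic titanium species 12 (not isolated), via benzylic iodide 13 (not isolated)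
Conditions: Cp2TiCl2, Zn, THF, rt (gives Cp2TiCl); slow addition of 9; then I2, rt → 40 °C; aq. NaH2PO4, Na2S2O3
Reagents that add atoms: none
Why: Cp2TiCl (trivalent titanium, made in the flask) opens the terminal epoxide of 9 homolytically at the more substituted C8–O bond (Nugent–RajanBabu opening) to radical 10, which adds 5-exo-trig to the cinnamyl double bond, forming the C8–C8' bond and ring A and leaving benzylic radical 11; a second Cp2TiCl captures 11 as 12, iodine turns 12 into benzylic iodide 13, and ionisation of 13 to a para-alkoxybenzyl (quinone-methide-type) cation, the electrophile of lignan biosynthesis, is followed by attack of the titanium alkoxide on C9, which closes ring B through the new O–C7' bond. The closest known reaction type is the titanocene-mediated radical cyclisation of epoxy cinnamyl ethers with iodine work-up, which has been used for 2,6-diaryl furofuran lignans. Ring A (C7–O–C9'–C8'–C8) closes by 5-exo-trig radical C–C formation and ring B (C8–C9–O–C7'–C8') by intramolecular SN1-like O-alkylation at C7'. C8 and C8' are set in the chair-like 5-exo transition state, where the C7 aryl group sits pseudo-equatorial (7,8-trans) and the CH2O–Ti arm and the alkene approach cis (8,8'-cis, the only isomer that can bicyclise), and C7' is set when the alkoxide attacks the planar cation so that the aryl group ends on the convex exo face (7',8'-trans); all three therefore follow from C7, while the epoxide configuration at C8 is erased in the radical. The step needs cyclisation of 10 to outrun its reduction by a second titanium (which would end in deoxygenation) and needs the secondary, not the primary, radical: slow addition of 9 to dilute Cp2TiCl and the fast styrene-type acceptor secure the first, the intrinsic preference for the more substituted radical the second, and the silyl and allyl aryl ethers are inert to the reagent.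

Step 9
Reactants: 14 differentiated syringaresinol diether
Product: 15 (7R,8S,7'R,8'S)-syringaresinol 4-O-TIPS ether (free 4'-phenol on unit S')
Conditions: Pd(PPh3)4 (cat.), morpholine, THF, rt
Reagents that add atoms: none
Why: Tsuji–Trost deallylation: zerovalent palladium ionises the aryl allyl ether to a π-allyl complex that morpholine captures; silyl ether and benzylic ring ethers are untouched.

Step 10
Reactants: 15 mono-phenol; 16 (S)-4-benzyl-3-(chloroacetyl)oxazolidin-2-one
Product: 17 S'-aryloxyacetyl imide (15 with its 4'-oxygen bonded to CH2C(=O)Xc, Xc of S configuration)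
Conditions: K2CO3, NaI (cat.), acetone, 50 °C
Reagents that add atoms: none
Why: Williamson O-alkylation of the hindered phenoxide by SN2 at the activated α-halo imide, helped by in situ Finkelstein exchange.

Step 11
Reactants: 17 S'-aryloxyacetyl imide; 18 4-(allyloxy)-3-methoxybenzaldehyde
Product: 19 syn-aldol adduct (S'–O–CH[C(=O)Xc]–CH(OH)–aryl, (2S,3R) in the propanoyl chain)
Conditions: Bu2BOTf, iPr2NEt, CH2Cl2, −78 → 0 °C; 18, −78 → 0 °C; pH 7 buffer (NaH2PO4/Na2HPO4), MeOH, H2O2
Reagents that add atoms: none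
Why: Evans syn-aldol: the Z boron enolate reacts through a closed chair transition state on the face left open by the (S)-benzyl auxiliary, setting both centres of G3 (they read 7R,8R after removal of the auxiliary, i.e. threo); the amine-buffered low temperature should spare the furofuran.

Step 12
Reactants: 19 syn-aldol adduct
Product: 20 threo diol (G3 7R,8R; free 7-OH and 9-OH)
Conditions: LiBH4, THF, MeOH (1 equiv), 0 °C
Reagents that add atoms: none
Why: Reductive removal of the Evans auxiliary by hydride attack at the exocyclic imide carbonyl gives the 1,3-diol without touching C8.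

Step 13
Reactants: 20 threo diol
Product: 21 G3 9-O-acetate (7-OH free)
Conditions: AcCl, 2,4,6-collidine, CH2Cl2, −78 °C
Reagents that add atoms: acetyl chloride CC(Cl)=O
Why: Selective acetylation of the primary hydroxyl over the hindered secondary benzylic one (acyl chloride with collidine at low temperature).

Step 14
Reactants: 21 G3 9-O-acetate
Product: 22 erythro ester (G3 7S,8R; 7-O-(4-nitrobenzoate), 9-O-acetate)
Conditions: 4-nitrobenzoic acid, PPh3, DIAD, THF, 0 °C → rt
Reagents that add atoms: 4-nitrobenzoic acid OC(=O)c1ccc(cc1)[N+](=O)[O-]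
Why: Mitsunobu reaction: SN2 displacement of the alkoxyphosphonium by the carboxylate inverts C7 and turns the threo unit into the erythro unit (7S,8R) required for G3.

Step 15
Reactants: 22 erythro ester
Product: 23 phenol (22 without TIPS; free 4-OH on unit S)
Conditions: Bu4NF, AcOH, THF, 0 °C
Reagents that add atoms: none
Why: Fluoride cleavage of the aryl silyl ether, buffered with acetic acid so that acetate, nitrobenzoate and allyl ether stay.

Step 16
Reactants: 23 phenol; 16 (S)-4-benzyl-3-(chloroacetyl)oxazolidin-2-one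
Product: 24 S-aryloxyacetyl imide (23 with its 4-oxygen bonded to CH2C(=O)Xc, Xc of S configuration)
Conditions: K2CO3, NaI (cat.), acetone, 50 °C
Reagents that add atoms: none
Why: Williamson O-alkylation as in step 10; anhydrous carbonate in acetone should leave the two esters intact.

Step 17
Reactants: 25 4-hydroxy-3-methoxybenzonitrile; 26 (R)-4-benzyl-3-(chloroacetyl)oxazolidin-2-one
Product: 27 (R)-4-benzyl-3-[(4-cyano-2-methoxyphenoxy)acetyl]oxazolidin-2-one
Conditions: K2CO3, NaI (cat.), acetone, 50 °C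
Reagents that add atoms: none
Why: Williamson O-alkylation of the acidic cyanophenol; the nitrile is a latent aldehyde that tolerates the boron aldol and borohydride steps.

Step 18
Reactants: 27 cyanophenoxyacetyl imide; 18 4-(allyloxy)-3-methoxybenzaldehyde
Product: 28 syn-aldol adduct ((2R,3S) in the propanoyl chain)
Conditions: Bu2BOTf, iPr2NEt, CH2Cl2, −78 → 0 °C; 18, −78 → 0 °C; pH 7 buffer (NaH2PO4/Na2HPO4), MeOH, H2O2
Reagents that add atoms: none
Why: Evans syn-aldol with the (R)-auxiliary through the closed chair transition state gives the enantiomeric syn series (7S,8S after reduction), which fixes C8 of G1 as S.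

Step 19
Reactants: 28 syn-aldol adduct
Product: 29 threo diol nitrile 4-{[(1S,2S)-1-[4-(allyloxy)-3-methoxyphenyl]-1,3-dihydroxypropan-2-yl]oxy}-3-methoxybenzonitrile
Conditions: LiBH4, THF, MeOH (1 equiv), 0 °C
Reagents that add atoms: none
Why: Reductive removal of the auxiliary; the aryl nitrile is not reduced by LiBH4 at this temperature.

Step 20
Reactants: 29 threo diol nitrile
Product: 30 threo diol aldehyde 4-{[(1S,2S)-1-[4-(allyloxy)-3-methoxyphenyl]-1,3-dihydroxypropan-2-yl]oxy}-3-methoxybenzaldehyde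
Conditions: DIBAL-H (iBu2AlH), CH2Cl2, −78 → −20 °C; aq. citric acid
Reagents that add atoms: water O
Why: DIBAL-H half-reduction of the nitrile to the N-aluminio aldimine and hydrolysis to the aldehyde; the diol is carried as its aluminium alkoxide and no ester is present yet.

Step 21
Reactants: 30 threo diol aldehyde
Product: 31 primary acetate (2S,3S)-3-[4-(allyloxy)-3-methoxyphenyl]-2-(4-formyl-2-methoxyphenoxy)-3-hydroxypropyl acetate
Conditions: AcCl, 2,4,6-collidine, CH2Cl2, −78 °C
Reagents that add atoms: acetyl chloride CC(Cl)=O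
Why: Selective acetylation of the primary hydroxyl as in step 13.

Step 22
Reactants: 31 primary acetate
Product: 32 erythro aldehyde (1R,2S)-3-acetoxy-1-[4-(allyloxy)-3-methoxyphenyl]-2-(4-formyl-2-methoxyphenoxy)propyl 4-nitrobenzoate
Conditions: 4-nitrobenzoic acid, PPh3, DIAD, THF, 0 °C → rt
Reagents that add atoms: 4-nitrobenzoic acid OC(=O)c1ccc(cc1)[N+](=O)[O-]
Why: Mitsunobu inversion at the benzylic C7 turns the threo (7S,8S) unit into the erythro (7R,8S) unit G1; the aryl aldehyde is inert under these conditions.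

Step 23
Reactants: 24 S-aryloxyacetyl imide; 32 erythro aldehyde
Product: 33 syn-aldol adduct (fully protected pentamer; G2 chain (2S,3R), imide at C9 of G2)
Conditions: Bu2BOTf, iPr2NEt, CH2Cl2, −78 → 0 °C; 32, −78 → 0 °C; pH 7 buffer (NaH2PO4/Na2HPO4), MeOH, H2O2
Reagents that add atoms: none
Why: Evans syn-aldol with the (S)-auxiliary joins the two large pieces and sets C7 and C8 of G2 (7R,8R, threo) through the closed chair transition state; acetate and benzoate esters are not enolised by Bu2BOTf and amine at low temperature.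

Step 24
Reactants: 33 protected pentamer
Product: 34 bis(O-allyl) ether of the target (all six aliphatic hydroxyls free)
Conditions: LiBH4 (excess), THF/MeOH, 0 °C → rt; aq. NH4Cl
Reagents that add atoms: none
Why: Borohydride reduction removes the auxiliary reductively (C9 of G2 becomes CH2OH) and cleaves the two acetates and two 4-nitrobenzoates by reduction in the same operation; no stereocentre is α to a carbonyl afterwards.

Step 25
Reactants: 34 bis(O-allyl) ether
Product: 35 target CNP0316493.1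
Conditions: Pd(PPh3)4 (cat.), morpholine, THF/MeOH, rt
Reagents that add atoms: none
Why: Tsuji–Trost deallylation of both guaiacyl allyl ethers under neutral conditions that leave the benzylic alcohols, the β-aryl ethers and the furofuran untouched.

**Compound list**

In the SMILES of titanium-bound intermediates the cyclopentadienyl rings are written as σ-bonded C5H5 groups.

1 | syringaldehyde | COc1cc(C=O)cc(OC)c1O | starting material
2 | 3,5-dimethoxy-4-(triisopropylsilyloxy)benzaldehyde | COc1cc(C=O)cc(OC)c1O[Si](C(C)C)(C(C)C)C(C)C | intermediate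
3 | racemic 1-[3,5-dimethoxy-4-(triisopropylsilyloxy)phenyl]prop-2-en-1-ol | COc1cc(C(O)C=C)cc(OC)c1O[Si](C(C)C)(C(C)C)C(C)C | intermediate
4 | (S)-[3,5-dimethoxy-4-(triisopropylsilyloxy)phenyl][(2R)-oxiran-2-yl]methanol | COc1cc(cc(OC)c1O[Si](C(C)C)(C(C)C)C(C)C)[C@H](O)[C@H]1CO1 | intermediate
5 | methyl sinapate | COC(=O)/C=C/c1cc(OC)c(O)c(OC)c1 | starting material
6 | methyl (E)-3-[4-(allyloxy)-3,5-dimethoxyphenyl]acrylate | COC(=O)/C=C/c1cc(OC)c(OCC=C)c(OC)c1 | intermediate
7 | (E)-3-[4-(allyloxy)-3,5-dimethoxyphenyl]prop-2-en-1-ol | OC/C=C/c1cc(OC)c(OCC=C)c(OC)c1 | intermediate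
8 | 2-(allyloxy)-5-[(E)-3-bromoprop-1-enyl]-1,3-dimethoxybenzene | BrC/C=C/c1cc(OC)c(OCC=C)c(OC)c1 | intermediate
9 | (2R)-2-[(S)-{[(E)-3-(4-allyloxy-3,5-dimethoxyphenyl)prop-2-enyl]oxy}[3,5-dimethoxy-4-(triisopropylsilyloxy)phenyl]methyl]oxirane | COc1cc(cc(OC)c1O[Si](C(C)C)(C(C)C)C(C)C)[C@H](OC/C=C/c1cc(OC)c(OCC=C)c(OC)c1)[C@H]1CO1 | intermediate
10 | β-titanoxy secondary radical at C8 (C9–O–TiClCp2) | COc1cc(cc(OC)c1O[Si](C(C)C)(C(C)C)C(C)C)[C@H](OC/C=C/c1cc(OC)c(OCC=C)c(OC)c1)[CH]CO[Ti](Cl)(C1C=CC=C1)C1C=CC=C1 | intermediate (not isolated)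
11 | cyclised 2,3-trans-3,4-cis tetrahydrofuran with benzylic radical at C7' | COc1cc(cc(OC)c1O[Si](C(C)C)(C(C)C)C(C)C)[C@@H]1OC[C@@H]([CH]c2cc(OC)c(OCC=C)c(OC)c2)[C@H]1CO[Ti](Cl)(C1C=CC=C1)C1C=CC=C1 | intermediate (not isolated)
12 | benzylic titanium species (C7'–TiClCp2) | COc1cc(cc(OC)c1O[Si](C(C)C)(C(C)C)C(C)C)[C@@H]1OC[C@@H](C([Ti](Cl)(C2C=CC=C2)C2C=CC=C2)c2cc(OC)c(OCC=C)c(OC)c2)[C@H]1CO[Ti](Cl)(C1C=CC=C1)C1C=CC=C1 | intermediate (not isolated)
13 | benzylic iodide (C7'–I, both epimers) | COc1cc(cc(OC)c1O[Si](C(C)C)(C(C)C)C(C)C)[C@@H]1OC[C@@H](C(I)c2cc(OC)c(OCC=C)c(OC)c2)[C@H]1CO[Ti](Cl)(C1C=CC=C1)C1C=CC=C1 | intermediate (not isolated)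
14 | (1R,3aS,4R,6aS)-4-[4-(allyloxy)-3,5-dimethoxyphenyl]-1-[3,5-dimethoxy-4-(triisopropylsilyloxy)phenyl]tetrahydro-1H,3H-furo[3,4-c]furan | COc1cc(cc(OC)c1O[Si](C(C)C)(C(C)C)C(C)C)[C@@H]1OC[C@@H]2[C@H]1CO[C@H]2c1cc(OC)c(OCC=C)c(OC)c1 | intermediate
15 | (7R,8S,7'R,8'S)-syringaresinol 4-O-TIPS ether | COc1cc(cc(OC)c1O[Si](C(C)C)(C(C)C)C(C)C)[C@@H]1OC[C@@H]2[C@H]1CO[C@H]2c1cc(OC)c(O)c(OC)c1 | intermediate
16 | (S)-4-benzyl-3-(chloroacetyl)oxazolidin-2-one | ClCC(=O)N1[C@@H](Cc2ccccc2)COC1=O | starting material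
17 | 15 O-alkylated at the 4'-phenol with CH2C(=O)Xc (S auxiliary) | COc1cc(cc(OC)c1O[Si](C(C)C)(C(C)C)C(C)C)[C@@H]1OC[C@@H]2[C@H]1CO[C@H]2c1cc(OC)c(OCC(=O)N2[C@@H](Cc3ccccc3)COC2=O)c(OC)c1 | intermediate
18 | 4-(allyloxy)-3-methoxybenzaldehyde | COc1cc(C=O)ccc1OCC=C | starting material
19 | syn-aldol adduct of 17 and 18, (2S,3R)-3-[4-(allyloxy)-3-methoxyphenyl]-3-hydroxy-2-(S'-aryloxy)propanoyl imide | COc1cc(cc(OC)c1O[Si](C(C)C)(C(C)C)C(C)C)[C@@H]1OC[C@@H]2[C@H]1CO[C@H]2c1cc(OC)c(O[C@H](C(=O)N2[C@@H](Cc3ccccc3)COC2=O)[C@H](O)c2ccc(OCC=C)c(OC)c2)c(OC)c1 | intermediate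
20 | threo diol: 4'-O-[(1R,2R)-1-(4-allyloxy-3-methoxyphenyl)-1,3-dihydroxypropan-2-yl] ether of 15 | COc1cc(cc(OC)c1O[Si](C(C)C)(C(C)C)C(C)C)[C@@H]1OC[C@@H]2[C@H]1CO[C@H]2c1cc(OC)c(O[C@H](CO)[C@H](O)c2ccc(OCC=C)c(OC)c2)c(OC)c1 | intermediate
21 | 20 acetylated at the primary hydroxyl (G3 9-O-acetate) | COc1cc(cc(OC)c1O[Si](C(C)C)(C(C)C)C(C)C)[C@@H]1OC[C@@H]2[C@H]1CO[C@H]2c1cc(OC)c(O[C@H](COC(C)=O)[C@H](O)c2ccc(OCC=C)c(OC)c2)c(OC)c1 | intermediate
22 | erythro ester: G3 (7S,8R), 7-O-(4-nitrobenzoate), 9-O-acetate, TIPS on unit S | COc1cc(cc(OC)c1O[Si](C(C)C)(C(C)C)C(C)C)[C@@H]1OC[C@@H]2[C@H]1CO[C@H]2c1cc(OC)c(O[C@H](COC(C)=O)[C@@H](OC(=O)c2ccc(cc2)[N+](=O)[O-])c2ccc(OCC=C)c(OC)c2)c(OC)c1 | intermediate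
23 | 22 without TIPS (free 4-phenol on unit S) | COc1cc(cc(OC)c1O)[C@@H]1OC[C@@H]2[C@H]1CO[C@H]2c1cc(OC)c(O[C@H](COC(C)=O)[C@@H](OC(=O)c2ccc(cc2)[N+](=O)[O-])c2ccc(OCC=C)c(OC)c2)c(OC)c1 | intermediate
24 | 23 O-alkylated at the 4-phenol with CH2C(=O)Xc (S auxiliary) | COc1cc(cc(OC)c1OCC(=O)N1[C@@H](Cc2ccccc2)COC1=O)[C@@H]1OC[C@@H]2[C@H]1CO[C@H]2c1cc(OC)c(O[C@H](COC(C)=O)[C@@H](OC(=O)c2ccc(cc2)[N+](=O)[O-])c2ccc(OCC=C)c(OC)c2)c(OC)c1 | intermediate
25 | 4-hydroxy-3-methoxybenzonitrile | COc1cc(C#N)ccc1O | starting material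
26 | (R)-4-benzyl-3-(chloroacetyl)oxazolidin-2-one | ClCC(=O)N1[C@H](Cc2ccccc2)COC1=O | starting material
27 | (R)-4-benzyl-3-[(4-cyano-2-methoxyphenoxy)acetyl]oxazolidin-2-one | COc1cc(C#N)ccc1OCC(=O)N1[C@H](Cc2ccccc2)COC1=O | intermediate
28 | syn-aldol adduct of 27 and 18, (2R,3S)-3-[4-(allyloxy)-3-methoxyphenyl]-2-(4-cyano-2-methoxyphenoxy)-3-hydroxypropanoyl imide | COc1cc([C@H](O)[C@H](C(=O)N2[C@H](Cc3ccccc3)COC2=O)Oc2ccc(C#N)cc2OC)ccc1OCC=C | intermediate
29 | 4-{[(1S,2S)-1-[4-(allyloxy)-3-methoxyphenyl]-1,3-dihydroxypropan-2-yl]oxy}-3-methoxybenzonitrile | COc1cc([C@H](O)[C@H](CO)Oc2ccc(C#N)cc2OC)ccc1OCC=C | intermediate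
30 | 4-{[(1S,2S)-1-[4-(allyloxy)-3-methoxyphenyl]-1,3-dihydroxypropan-2-yl]oxy}-3-methoxybenzaldehyde | COc1cc([C@H](O)[C@H](CO)Oc2ccc(C=O)cc2OC)ccc1OCC=C | intermediate
31 | (2S,3S)-3-[4-(allyloxy)-3-methoxyphenyl]-2-(4-formyl-2-methoxyphenoxy)-3-hydroxypropyl acetate | COc1cc([C@H](O)[C@H](COC(C)=O)Oc2ccc(C=O)cc2OC)ccc1OCC=C | intermediate
32 | (1R,2S)-3-acetoxy-1-[4-(allyloxy)-3-methoxyphenyl]-2-(4-formyl-2-methoxyphenoxy)propyl 4-nitrobenzoate | COc1cc([C@@H](OC(=O)c2ccc(cc2)[N+](=O)[O-])[C@H](COC(C)=O)Oc2ccc(C=O)cc2OC)ccc1OCC=C | intermediate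
33 | syn-aldol adduct of 24 and 32 (G1 and G3: 7-O-(4-nitrobenzoate), 9-O-acetate, 4-O-allyl; G2: free 7-OH, C9 as the (S)-Xc imide) | COc1cc([C@@H](OC(=O)c6ccc(cc6)[N+](=O)[O-])[C@H](COC(C)=O)Oc2ccc([C@@H](O)[C@@H](C(=O)N6[C@@H](Cc7ccccc7)COC6=O)Oc3c(OC)cc([C@@H]4OC[C@@H]5[C@H]4CO[C@H]5c4cc(OC)c(O[C@H](COC(C)=O)[C@@H](OC(=O)c6ccc(cc6)[N+](=O)[O-])c5ccc(OCC=C)c(OC)c5)c(OC)c4)cc3OC)cc2OC)ccc1OCC=C | intermediate
34 | target with both guaiacyl phenols as allyl ethers | COc1cc([C@@H](O)[C@H](CO)Oc2ccc([C@@H](O)[C@@H](CO)Oc3c(OC)cc([C@@H]4OC[C@@H]5[C@H]4CO[C@H]5c4cc(OC)c(O[C@H](CO)[C@@H](O)c5ccc(OCC=C)c(OC)c5)c(OC)c4)cc3OC)cc2OC)ccc1OCC=C | intermediate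
35 | CNP0316493.1 | COc1cc([C@@H](O)[C@H](CO)Oc2ccc([C@@H](O)[C@@H](CO)Oc3c(OC)cc([C@@H]4OC[C@@H]5[C@H]4CO[C@H]5c4cc(OC)c(O[C@H](CO)[C@@H](O)c5ccc(O)c(OC)c5)c(OC)c4)cc3OC)cc2OC)ccc1O | target

**Step count and risks**

Total step count: 25. Longest linear sequence: 16 steps (steps 4–16, then 23–25; the sequence through steps 1–3 and 7 onward is equally long).

Steps most likely to fail:

1. Step 8 (key cascade). Radical 10 may be reduced by a second Cp2TiCl before it cyclises, followed by β-elimination and loss of the oxygen function. The 5-exo closure may be incompletely cis-selective, and the trans isomer cannot close ring B. Capture of the benzylic cation may show poor facial selectivity (C7' epimer). Fallback: from 9, run only the titanocene opening and 5-exo cyclisation and quench with aqueous acid, which should give the monocyclic alcohol [(2R,3S,4S)-4-(4-allyloxy-3,5-dimethoxybenzyl)-2-(3,5-dimethoxy-4-triisopropylsilyloxyphenyl)tetrahydrofuran-3-yl]methanol F1. Ring B is then closed in a separate polar step by DDQ in CH2Cl2: hydride abstraction from the electron-rich benzylic CH2 and capture of the cation by the cis hydroxymethyl group. This returns to 14.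

2. Step 3 (kinetic resolution). The rate ratio may be low for an aryl vinyl carbinol. The Lewis acid may ionise the electron-rich benzylic allylic alcohol (racemisation, allylic transposition), and isopropanol may open the product epoxide. Fallback: from 3, resolve with immobilised Candida antarctica lipase B and vinyl acetate to the (R)-acetate (R)-1-[3,5-dimethoxy-4-(triisopropylsilyloxy)phenyl]allyl acetate F2, separated from unreacted (S)-3. Methanolysis (K2CO3, MeOH, 0 °C) gives (R)-1-[3,5-dimethoxy-4-(triisopropylsilyloxy)phenyl]prop-2-en-1-ol F3. Complete, reagent-matched epoxidation (Ti(OiPr)4, L-(+)-diisopropyl tartrate, tBuOOH) returns to 4.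

3. Step 14 (Mitsunobu inversion; the same operation recurs in step 22). The activated, electron-rich benzylic alkoxyphosphonium may ionise and lose stereospecificity, and displacement next to the 2,6-dimethoxyphenoxy group may be slow. Fallback: from 21, oxidise the benzylic alcohol with Dess–Martin periodinane to the aryl ketone F4 (G3 C7 ketone, 8R, 9-O-acetate). Chelation-controlled reduction with Zn(BH4)2 in Et2O at −30 °C (anti, that is erythro, for α-aryloxy ketones) should give the erythro alcohol F5 (G3 7S,8R, 9-O-acetate). Acylation with 4-nitrobenzoyl chloride and pyridine returns to 22.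

Further compounds
F1 | step 8 | [(2R,3S,4S)-4-(4-allyloxy-3,5-dimethoxybenzyl)-2-(3,5-dimethoxy-4-triisopropylsilyloxyphenyl)tetrahydrofuran-3-yl]methanol | COc1cc(cc(OC)c1O[Si](C(C)C)(C(C)C)C(C)C)[C@@H]1OC[C@@H](Cc2cc(OC)c(OCC=C)c(OC)c2)[C@H]1CO
F2 | step 3 | (R)-1-[3,5-dimethoxy-4-(triisopropylsilyloxy)phenyl]allyl acetate | COc1cc(cc(OC)c1O[Si](C(C)C)(C(C)C)C(C)C)[C@H](OC(C)=O)C=C
F3 | step 3 | (R)-1-[3,5-dimethoxy-4-(triisopropylsilyloxy)phenyl]prop-2-en-1-ol | COc1cc(cc(OC)c1O[Si](C(C)C)(C(C)C)C(C)C)[C@H](O)C=C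
F4 | step 14 | aryl ketone from 21 (G3 C7 oxidised to C=O, 8R, 9-O-acetate) | COc1cc(cc(OC)c1O[Si](C(C)C)(C(C)C)C(C)C)[C@@H]1OC[C@@H]2[C@H]1CO[C@H]2c1cc(OC)c(O[C@H](COC(C)=O)C(=O)c2ccc(OCC=C)c(OC)c2)c(OC)c1
F5 | step 14 | erythro alcohol (G3 7S,8R, free 7-OH, 9-O-acetate) | COc1cc(cc(OC)c1O[Si](C(C)C)(C(C)C)C(C)C)[C@@H]1OC[C@@H]2[C@H]1CO[C@H]2c1cc(OC)c(O[C@H](COC(C)=O)[C@@H](O)c2ccc(OCC=C)c(OC)c2)c(OC)c1
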